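The data were computed for substances that don't exist, noise included.

The ratio of target at 4.00 h to target at 10.0 h in the winter run, 42.6% over 25.7%, gives a loss constant λ, the logarithm of the ratio over the time between, of 0.0842 h⁻¹. Between 2.00 h and 4.00 h the same reckoning gives 0.111 h⁻¹, a larger constant. So in the winter run λ falls with time, and this reckoning reads the loss as first order in target and in a second concentration that runs down, presumably the reagent's: a second-order loss.

| flask | starting material | reagent in the second phase | protic impurity | remark | time | volume of the second phase over the first |
|---|---|---|---|---|---|---|
| summer | 0.20 M | 1.5 equiv | 0.060 M | the very flask that is asked about, followed so far |  |  |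
| winter | 0.30 M | 1.5 equiv | 0.060 M | run made earlier |  |  |
| flask | 0.20 M | 1.50 equiv | 0.0600 M |  | 25 h | 0.25 |

| summer: time / min | summer: target / % | winter: time / h | winter: target / % |
|---|---|---|---|
| 30.0 | 36.3 | 0.833 | 53.5 |
| 60.0 | 47.9 | 2.00 | 53.2 |
| 90.0 | 50.7 | 4.00 | 42.6 |
| 120 | 50.4 | 10.0 | 25.7 |

(each reading ± 0.5 percentage points)

- in the second phase: reagent in the second phase; everything else is in the first
- charges count per volume of the first phase; a concentration in a rate is the amount of a species over the volume of its own phase; every rate counts per litre of the first phase
- the numbers in the tables scatter by 0.5 percentage points (one standard deviation)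
- the earlier runs hold the two phases in the same ratio of volumes as the flask asked about

- red: doubling the transfer coefficient of the reagent in the second phase, all else as stated
- violet: doubling the amount of reagent in the second phase, all else as stated

* target at 25 h, in percent of the starting material charged
* the change that raises the amount of target at 25 h, in percent of the starting material charged most ("none" if none brings more than 2 percentage points) (red / violet / none)
* amount of target at 25 h, in percent of the starting material charged, after red

At fixed equivalents the reagent goes with the charge, so the quantity carried is the specific loss constant κ, λ over the charge of starting material, 0.281 M⁻¹ h⁻¹. For the flask at 0.20 M, κ gives 0.0562 h⁻¹, and from 50.4% at 120 min target reaches 13.9% at 25 h. The rise in the flask ends by about 90.0 min, far earlier than the asked time, so red should change little, while violet should double λ and lower target. This reckoning therefore says none.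

The forecast differs on that choice: 16.5% (from 10% to 20%), best violet, and 19% after red (from 12% to 24%), with the words “Second-order decay compresses both gains, but violet still looks best.”

The flask gives 14.1%, best none, and 14.1% after red; red changes target by −0.0062 percentage points, violet by −11 points.

    reagent in the reaction phase ⇌ reagent in the second phase, rate k1*([reagent in the reaction phase] - [reagent in the second phase]/K1) per volume of the first phase (partition coefficient = 0.530, kL = 3.60 h⁻¹)
    starting material + reagent in the reaction phase ⇌ target (K = 12.0 M⁻¹, k = 5.30 M⁻¹ h⁻¹)
    reagent in the reaction phase + target → over-reacted product (k = 0.810 M⁻¹ h⁻¹)
    reagent in the reaction phase ⇌ dormant form (K = 0.420, k = 0.0380 h⁻¹)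
    starting material + protic impurity → quenched substrate (k = 0.370 M⁻¹ h⁻¹)

The over-reaction takes a large part of the target: without that step the flask holds 52.1%. That step gives target a momentary loss constant k3[B], with [B] the reagent in the reaction phase, of 0.0981 h⁻¹ at 2.50 h and 0.0395 h⁻¹ at 25.0 h, on either side of the carried 0.0562 h⁻¹. Violet is the second flask: twice that constant predicts a fall of 10 points, and the simulated fall is 11 points.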